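The reading comes at 50 s, so I follow one substrate molecule and ask where it stands by then.

the same everywhere: reagent 1.20 M; time 50 s

| flask | substrate |
|---|---|
| south-west | 0.060 M |
| east | 0.12 M |
| north | 0.25 M |
| south | 0.50 M |
| south-east | 1.0 M |

    reagent + single product → bis adduct (k1 = 0.0332 M⁻¹ s⁻¹)
    substrate + bis adduct ⇌ idle adduct, settled at all times (K2 = 2.74 M⁻¹)
    substrate + reagent → single product (k3 = 0.0701 M⁻¹ s⁻¹)

- [bis adduct] (only what is free in solution) at the end for south-west, east, north, south, south-east, in this order
- the course of these numbers from the first flask to the last (hardly changes / rises all the way / falls all the way / falls, then rises / rises, then falls)

The molecule takes a first reagent to become single product, then a second to become bis adduct, which free substrate may hold as idle adduct. Before reckoning, I ask which given numbers must be known well. Cutting the second passage's constant, 0.0332 M⁻¹ s⁻¹, by a factor of 2 brings my reckoning below to 52.1%. The same cut in the first passage's constant, 0.0701 M⁻¹ s⁻¹, brings it to 60.6%, so both matter. The binding constant 2.74 M⁻¹ times the charged substrate is 0.164 in the south-west flask but 2.74 in the south-east flask, so it matters mainly at the top of the row. The reagent charge matters through its shrinking: two reagents per substrate come to 10.0% of the charge in the south-west flask and 167% in the south-east flask.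

Now the number. With reagent held at its charge, both passages are pseudo-first-order, with half-lives 8.24 s and 17.4 s. Together they give 75.4%. This is the held yield, the chance that one substrate molecule has become bis adduct by the reading while reagent stays at its charge. For the south-west flask I commit to 0.0453 M. I stop short of the south-east flask, where paying for that yield takes 1.51 M of reagent, more than the 1.20 M charged. For the course I use a rough score, not a proof: a bend at the top scores that demand over the charge, a steady rise scores the inverse, and the other courses score nothing, since the held-yield figure climbs with the charge. So I commit to a course that rises, then falls.

The forecast reads 0.043 M, 0.082 M, 0.146 M, 0.22 M and 0.19 M, a course that rises, then falls, noting that at the top “the reagent runs short”.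

The simulation gives 0.0432 M, 0.0821 M, 0.150 M, 0.222 M and 0.192 M, a course that rises, then falls, turning at 0.64 M of substrate.

In the south-west flask, with 92% of the reagent left, the reading stands at 95.5% of the held-yield figure. In the east flask, the same figure is 0.0905 M against the reading 0.0821 M. The simulated south-west run read ten times later gives 0.0600 M of free bis adduct against 0.0432 M at 50 s, so the time of reading is one part of the gap between that flask's reading and its charge. At 50.0 s, the south-west flask holds 25.4% of its charged substrate as single product.

The constants come from no measurement.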